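**Retrosynthetic overview**
- The (2S)-flavanone is opened at the O1–C2 bond of ring C. This is an enantioselective intramolecular oxa-Michael addition that sets C2, and it leads back to (E)-2',4',4-trihydroxy-3,5-diprenylchalcone.
- The chalcone is cut at Cα=Cβ (Claisen–Schmidt) into 2',4'-dihydroxyacetophenone (ring A) and 4-hydroxy-3,5-diprenylbenzaldehyde (ring B).
- The diprenyl aldehyde comes from twofold ortho C-prenylation of 4-hydroxybenzaldehyde with prenyl bromide.
- Rings A and B are bought. Ring C is the only ring formed and it is formed last. No protecting groups are used.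

Assumption: the recombinant enzyme in step 3 (expressed in E. coli from a purchased synthetic gene) is treated as a catalyst, so its preparation is not counted as a synthetic step.

**Step 1**
Reactants: 1 4-hydroxybenzaldehyde; 2 prenyl bromide (1-bromo-3-methylbut-2-ene)
Product: 4 4-hydroxy-3,5-bis(3-methylbut-2-enyl)benzaldehyde, via 4-hydroxy-3-prenylbenzaldehyde 3 (not isolated)
Conditions: 2 (2.5 equiv, added in portions), KOH (3 equiv, 10% aq), H2O, 0 °C to rt, 24 h; then dilute HCl to pH 5; chromatography (recovered 1 and 3 are recycled)
Reagents that add atoms: prenyl bromide (2), CC(C)=CCBr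
Why: This is an ortho C-alkylation of an ambident phenoxide (SN2 C-prenylation), in which water hydrogen-bonds the phenoxide oxygen so the soft allylic bromide is attacked by the ortho carbon, the dienone re-aromatises, and with the para position blocked by CHO the second prenyl group can only enter the other ortho position; no stereocenter is formed.

**Step 2**
Reactants: 4 4-hydroxy-3,5-bis(3-methylbut-2-enyl)benzaldehyde; 5 2',4'-dihydroxyacetophenone
Product: 7 (E)-1-(2,4-dihydroxyphenyl)-3-[4-hydroxy-3,5-bis(3-methylbut-2-enyl)phenyl]prop-2-en-1-one (3,5-diprenylisoliquiritigenin), via racemic aldol adduct 6 (not isolated)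
Conditions: KOH (50% aq, 12 equiv), EtOH, N2, rt to 40 °C, 48 h; then cold dilute HCl to pH 5; chromatography or crystallisation to remove any trace of racemic flavanone
Reagents that add atoms: none
Why: This is a Claisen–Schmidt (crossed aldol) condensation, in which the ketone enolate adds to the non-enolisable aldehyde, E1cB loss of water from 6 gives the conjugated and thermodynamically preferred (E)-enone, the 2'-phenoxide chalcone is the resting state in strong base so ring C does not close, and the prenyl groups are inert to hydroxide; no stereocenter remains.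

**Step 3**
Reactants: 7 (E)-3,5-diprenylisoliquiritigenin
Product: 8 (2S)-7-hydroxy-2-[4-hydroxy-3,5-bis(3-methylbut-2-enyl)phenyl]-2,3-dihydrochromen-4-one (target)
Conditions: recombinant chalcone isomerase from Medicago sativa (type 2 enzyme, 0.1 mol%), KH2PO4/K2HPO4 buffer (50 mM, pH 7.0)/DMSO 9:1, hydroxypropyl-β-cyclodextrin (2 equiv), 7 at 0.5 mM, N2, dark, 25 °C, 2–6 h; EtOAc extraction, short neutral silica plug
Reagents that add atoms: none
Why: Proposed new method: an enzyme-catalysed enantioselective 6-endo-trig intramolecular oxa-Michael addition (O1–C2 bond, ring C) on a ring-B-diprenylated 6'-deoxychalcone, a substrate type on which chalcone isomerase has not been shown to work; mechanistically the legume enzyme anchors the 4'-OH of ring A by hydrogen bonds (asparagine/threonine), breaks the 2'-OH···O=C chelate, polarises the carbonyl through an arginine/threonine/tyrosine–water network and holds the 2'-oxyanion over the Si face of C-β only, so that C–O bond formation and C-3 protonation inside the active site give the (2S)-flavanone, while the apolar open cleft of this fold (evolved from a fatty-acid-binding pocket) should take up the two prenyl chains, the uncatalysed racemic background is negligible at pH 7 because the 2'-OH is chelated, and the aqueous equilibrium lies well on the flavanone side; the closest known reaction type is the chalcone-isomerase cyclisation of isoliquiritigenin to (2S)-liquiritigenin, with the thiourea-catalysed oxa-Michael cyclisation of ester-activated chalcones as its small-molecule counterpart.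

**Compound list**
1 | 4-hydroxybenzaldehyde | O=Cc1ccc(O)cc1 | starting material
2 | prenyl bromide (1-bromo-3-methylbut-2-ene) | CC(C)=CCBr | starting material
3 | 4-hydroxy-3-(3-methylbut-2-enyl)benzaldehyde (not isolated) | CC(C)=CCc1cc(C=O)ccc1O | intermediate
4 | 4-hydroxy-3,5-bis(3-methylbut-2-enyl)benzaldehyde | CC(C)=CCc1cc(C=O)cc(CC=C(C)C)c1O | intermediate
5 | 2',4'-dihydroxyacetophenone, 1-(2,4-dihydroxyphenyl)ethanone | CC(=O)c1ccc(O)cc1O | starting material
6 | racemic 1-(2,4-dihydroxyphenyl)-3-hydroxy-3-[4-hydroxy-3,5-bis(3-methylbut-2-enyl)phenyl]propan-1-one (not isolated) | CC(C)=CCc1cc(C(O)CC(=O)c2ccc(O)cc2O)cc(CC=C(C)C)c1O | intermediate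
7 | (E)-1-(2,4-dihydroxyphenyl)-3-[4-hydroxy-3,5-bis(3-methylbut-2-enyl)phenyl]prop-2-en-1-one | CC(C)=CCc1cc(/C=C/C(=O)c2ccc(O)cc2O)cc(CC=C(C)C)c1O | intermediate
8 | (2S)-7-hydroxy-2-[4-hydroxy-3,5-bis(3-methylbut-2-enyl)phenyl]-2,3-dihydrochromen-4-one | CC(C)=CCc1cc([C@@H]2CC(=O)c3ccc(O)cc3O2)cc(CC=C(C)C)c1O | target

**Step count**
Total step count: 3.
Longest linear sequence: 3 (1 → 4 → 7 → 8).

**Steps most likely to fail**

*Step 3 (the new step).*
- The cleft may not accept a ring B that carries two prenyl chains.
- The very lipophilic substrate may stay out of solution.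
- Long contact times would let the slow racemic background count.
- The ee is read by chiral HPLC. The (2S) configuration is confirmed by circular dichroism, with a positive n→π* band near 330 nm and a negative π→π* band near 290–310 nm.
- The product must be kept away from base, because 4'-hydroxyflavanones racemise by ring opening.

The fallback uses known chemistry, sets out from 7 and comes back at 8. Compound 7 is cyclised by the classical base-mediated chalcone–flavanone isomerisation (NaOAc, EtOH, reflux) to the racemic flavanone F1. F1 is then resolved by preparative HPLC on an amylose tris(3,5-dimethylphenylcarbamate) phase (hexane/i-PrOH) to give 8. The unwanted (2R)-enantiomer F2 is re-equilibrated with NaOAc/EtOH back to F1 and recycled, so material is not lost.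

*Step 1.*
- About 25–35% of 4 is expected.
- O-prenyl ether, mono-prenyl compound 3 and hydrolysed bromide compete with the desired product.

The fallback replaces phenoxide alkylation by cross-coupling, sets out from 1 and comes back at 4. Compound 1 is brominated (Br2, 2.1 equiv, AcOH, rt) to 3,5-dibromo-4-hydroxybenzaldehyde F3. F3 then undergoes a twofold Suzuki–Miyaura coupling with 3-methylbut-2-enylboronic acid pinacol ester (2.6 equiv). The coupling uses PdCl2(dppf) (5 mol%) and K3PO4 in THF/H2O at 60 °C, and delivers both linear prenyl groups to give 4.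

*Step 2.*
- The aldehyde reacts as its deactivated phenoxide and the ketone as a bis-phenoxide.
- The condensation is therefore slow, and about 40–55% is expected.

The fallback masks the acidic phenols, sets out from 4 and 5, and comes back at 7.
- Compound 5 is selectively etherified at the non-chelated 4-OH (MOMCl, K2CO3, acetone, rt) to 1-[2-hydroxy-4-(methoxymethoxy)phenyl]ethanone F4.
- Compound 4 is etherified in the same way (reflux) to 4-(methoxymethoxy)-3,5-bis(3-methylbut-2-enyl)benzaldehyde F5.
- F4 and F5 condense smoothly (KOH, EtOH/H2O, rt, then dilute HCl) to the bis-MOM chalcone F6.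
- Brief acid methanolysis (aq HCl, MeOH, 50 °C, monitored so that the prenyl phenol does not close to a chroman) releases 7.

**Further compounds**
F1 | step 3 | racemic 7-hydroxy-2-[4-hydroxy-3,5-bis(3-methylbut-2-enyl)phenyl]-2,3-dihydrochromen-4-one | CC(C)=CCc1cc(C2CC(=O)c3ccc(O)cc3O2)cc(CC=C(C)C)c1O
F2 | step 3 | (2R)-7-hydroxy-2-[4-hydroxy-3,5-bis(3-methylbut-2-enyl)phenyl]-2,3-dihydrochromen-4-one | CC(C)=CCc1cc([C@H]2CC(=O)c3ccc(O)cc3O2)cc(CC=C(C)C)c1O
F3 | step 1 | 3,5-dibromo-4-hydroxybenzaldehyde | O=Cc1cc(Br)c(O)c(Br)c1
F4 | step 2 | 1-[2-hydroxy-4-(methoxymethoxy)phenyl]ethanone | COCOc1ccc(C(C)=O)c(O)c1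
F5 | step 2 | 4-(methoxymethoxy)-3,5-bis(3-methylbut-2-enyl)benzaldehyde | COCOc1c(CC=C(C)C)cc(C=O)cc1CC=C(C)C
F6 | step 2 | (E)-1-[2-hydroxy-4-(methoxymethoxy)phenyl]-3-[4-(methoxymethoxy)-3,5-bis(3-methylbut-2-enyl)phenyl]prop-2-en-1-one | COCOc1ccc(C(=O)/C=C/c2cc(CC=C(C)C)c(OCOC)c(CC=C(C)C)c2)c(O)c1
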